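**Plan**

- Numbering in each half follows 2-benzoxepine: C1 lactone carbonyl, O2, C3H2, C4 (alkene carbon bearing the carboxyl), C5, C5a, C6 (isopropyl carbon), C7, C8, C9 (carbinol carbon bearing the exocyclic CH2–O), C9a. Ring A is the cyclohexane, ring B the oxepinone.
- Cuts: first the only bond between the halves, the ester O–CH2 bond on the exocyclic carbon at C9 of the acylated half, which gives a C4 enoic acid with a free C9 diol and a C9 spiro-oxirane of opposite handedness. Then, in the common racemic monomer: C4=C5 (metathesis), O2–C3 (carboxylate alkylation), C1–C9a (capture of CO2), C9–CH2 (Suzuki coupling), C5–C5a (vinyl conjugate addition).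
- Enabling feature: the two ring A/ring B halves are mirror images at C5a, C6, C9 and C9a and differ only at the exocyclic C9–CH2–O unit (diol in one, CH2–O acylated by the C4 carboxyl of the other). An oxirane spanning C9 and that CH2 in one antipode is therefore the electrophile for the C4 carboxylate of the other.
- Forward: ring A is bought as 4-isopropylcyclohexanone, ring B is closed by metathesis in the racemic series, the oxirane is closed on one antipode only and opened again when the antipodes are joined, and the tert-butyl esters are removed by acid.
- Stereochemistry: relative configuration is relayed from C6 (vinyl anti to isopropyl, CO2 anti to vinyl, osmylation of the C9 methylene from the equatorial face). Absolute configuration of both halves comes from one copper–bis(oxazoline) kinetic resolution that leaves one antipode as diol and turns the other into the epoxide precursor.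

Key step: step 12

Assumption on the chemistry: the sense of the resolution in steps 8 and 9 cannot be predicted for this scaffold. The (R,R) ligand is written, and the mirror-image ligand is used instead if the configurational assignment shows the opposite sense.
Compounds 2, 4, 5, 6, 8, 10, 11, 12 and 13 are racemic; one antipode is drawn and named with starred descriptors.
Steps 8 and 9 are the two outcomes of a single flask operation: step 8 gives the sulfonylated antipode, step 9 the antipode that is left untouched.

**Route**

Step 1
Reactants: 1 4-isopropylcyclohexanone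
Product: 2 (±)-cryptone (4-isopropylcyclohex-2-en-1-one)
Conditions: Pd(OCOCF3)2 (5 mol %), DMSO (10 mol %), O2 (1 atm), AcOH, 80 °C
Reagents that add atoms: none
Why: Aerobic dehydrogenation of a cyclohexanone by divalent palladium (α-palladation of the enol, β-hydride elimination, reoxidation of zerovalent palladium by O2) is established for 4-substituted cyclohexanones and should stop at the enone with the DMSO-ligated trifluoroacetate catalyst; the ketone is symmetric, so only one enone, racemic at C4, can form.

Step 2
Reactants: 2 (±)-cryptone; 3 vinylmagnesium bromide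
Product: 4 racemic trans silyl enol ether trimethyl{[(3R*,4R*)-3-ethenyl-4-isopropylcyclohex-1-en-1-yl]oxy}silane
Conditions: CuBr·SMe2 (10 mol %), TMSCl, THF, −78 °C; Et3N, cold aq NaHCO3, pentane
Reagents that add atoms: chlorotrimethylsilane, C[Si](C)(C)Cl
Why: Copper-catalysed, TMSCl-accelerated conjugate addition of the Grignard reagent should deliver the vinyl group to C3 anti to the neighbouring C4 isopropyl group (axial attack on the half-chair, syn face shielded by isopropyl), which sets the 3,4-trans relationship and fixes the enolate regiospecifically as the C1=C2 silyl enol ether.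

Step 3
Reactants: 4 racemic trans silyl enol ether
Product: 6 racemic enol triflate (3R*,4R*)-3-ethenyl-4-isopropylcyclohex-1-en-1-yl trifluoromethanesulfonate, via lithium enolate 5 (not isolated)
Conditions: MeLi, THF, 0 °C; then PhNTf2, −78 °C to rt
Reagents that add atoms: N-phenylbis(trifluoromethanesulfonimide), O=S(=O)(N(c1ccccc1)S(=O)(=O)C(F)(F)F)C(F)(F)F
Why: Cleavage of the silyl enol ether with methyllithium releases the regiodefined lithium enolate without equilibration, and O-sulfonylation with the N-aryl triflimide (standard enol triflate synthesis) keeps the double bond at C1=C2; no stereocentre is touched.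

Step 4
Reactants: 6 racemic enol triflate; 7 bis(pinacolatoboryl)methane
Product: 8 racemic allylboronate 2-{[(3R*,4R*)-3-ethenyl-4-isopropylcyclohex-1-en-1-yl]methyl}-4,4,5,5-tetramethyl-1,3,2-dioxaborolane
Conditions: Pd[P(t-Bu)3]2 (5 mol %), aq KOH, 1,4-dioxane, rt
Reagents that add atoms: none
Why: Suzuki–Miyaura coupling of a geminal diboron reagent with an alkenyl electrophile on zerovalent palladium; the geminal reagent transmetalates much faster than the monoboronate product because the second boron stabilises the developing α-boryl carbanion, so a single C(sp2)–C(sp3) bond should form and the allylic boronate should survive.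

Step 5
Reactants: 8 racemic allylboronate; 9 tert-butyl 2-(bromomethyl)acrylate
Product: 11 racemic triene diester tert-butyl 2-({[(1S*,2R*,3R*)-2-ethenyl-3-isopropyl-6-methylidenecyclohexane-1-carbonyl]oxy}methyl)prop-2-enoate, via potassium carboxylate 10 (not isolated)
Conditions: [1,3-bis(2,6-diisopropylphenyl)imidazol-2-ylidene]CuCl (10 mol %), KOt-Bu (1.1 equiv), CO2 (1 atm), THF, 70 °C; then 9, DMF, rt
Reagents that add atoms: carbon dioxide, O=C=O
Why: Transmetalation to an allyl complex of monovalent copper and SE2′ insertion of CO2 (the known copper–carbene carboxylation of allylboronates, selective for the γ-terminus) should place the carboxylate on the ring carbon and shift the alkene to the exocyclic position, with CO2 expected to approach anti to the adjacent vinyl group as electrophiles do with 3-substituted cyclohexanone enolates, which sets the future C9a trans to C5a; the potassium carboxylate is then O-alkylated by the activated allylic bromide in a medium no more basic than carbonate, which should leave the β,γ-unsaturated ester unconjugated.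

Step 6
Reactants: 11 racemic triene diester
Product: 12 racemic methylene oxepinone tert-butyl (5aS*,6R*,9aS*)-6-isopropyl-9-methylidene-1-oxo-1,3,5a,6,7,8,9,9a-octahydro-2-benzoxepine-4-carboxylate
Conditions: second-generation Hoveyda–Grubbs catalyst RuCl2(H2IMes)(=CH-C6H4-2-O-i-Pr) (5 mol %), 1,4-benzoquinone (10 mol %), toluene (5 mM), 80 °C
Reagents that add atoms: none
Why: Ring-closing metathesis starting at the monosubstituted vinyl group and ending on the 2-substituted acrylate should close ring B with its trisubstituted C4=C5 enoate, helped by the trans-diequatorial (gauche) placement of the two arms on ring A; the exocyclic 1,1-disubstituted alkene could only close to a tetrasubstituted alkene, which this catalyst forms far more slowly, and benzoquinone suppresses hydride-induced alkene migration.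

Step 7
Reactants: 12 racemic methylene oxepinone
Product: 13 racemic diol tert-butyl (5aS*,6R*,9S*,9aS*)-9-hydroxy-9-(hydroxymethyl)-6-isopropyl-1-oxo-1,3,5a,6,7,8,9,9a-octahydro-2-benzoxepine-4-carboxylate
Conditions: OsO4 (2 mol %), NMO (1.2 equiv), acetone–H2O, 0 °C to rt; aq Na2SO3
Reagents that add atoms: N-methylmorpholine N-oxide, C[N+]1([O-])CCOCC1; water, O
Why: Upjohn dihydroxylation is selective for the electron-neutral exocyclic alkene over the electron-poor trisubstituted enoate, and the bulky osmium reagent is expected to attack C9 from the equatorial face (the axial face carries the syn-axial hydrogens at C5a and C7), which gives the equatorial tertiary hydroxyl and the axial CH2OH.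

Step 8
Reactants: 13 racemic diol tert-butyl ester
Product: 14 primary tosylate tert-butyl ester of the (5aR,6S,9R,9aR) antipode, tert-butyl (5aR,6S,9R,9aR)-9-hydroxy-6-isopropyl-9-{[(4-methylbenzenesulfonyl)oxy]methyl}-1-oxo-1,3,5a,6,7,8,9,9a-octahydro-2-benzoxepine-4-carboxylate
Conditions: Cu(OTf)2 (10 mol %), (R,R)-Ph-box [2,2′-(propane-2,2-diyl)bis((4R)-4-phenyl-4,5-dihydrooxazole)] (10 mol %), TsCl (0.5 equiv), K2CO3, CH2Cl2, 0 °C; silica gel chromatography (less polar fraction)
Reagents that add atoms: p-toluenesulfonyl chloride, Cc1ccc(cc1)S(=O)(=O)Cl
Why: Proposed new method: kinetic resolution of a racemic primary/tertiary 1,2-diol by chiral-copper-catalysed monosulfonylation; the vicinal diol is expected to chelate the divalent copper–bis(oxazoline) complex, which acidifies and exposes the primary hydroxyl for sulfonylation by TsCl, and the antipode whose C8 and C9a flanks of the quaternary C9 fit the C2-symmetric phenyl pockets should react faster, so that half an equivalent of TsCl tosylates one antipode only; the closest known reaction type is the copper–bis(oxazoline)-catalysed enantioselective monosulfonylation and monobenzoylation of chelating vicinal diols (desymmetrisation of meso diols, kinetic resolution of racemic secondary diols); no stereocentre is created, the step only sorts the antipodes, and the sense is to be assigned by anomalous-dispersion crystallography of 14.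

Step 9
Reactants: 13 racemic diol tert-butyl ester
Product: 15 diol tert-butyl ester of the (5aS,6R,9S,9aS) antipode, enantioenriched tert-butyl (5aS,6R,9S,9aS)-9-hydroxy-9-(hydroxymethyl)-6-isopropyl-1-oxo-1,3,5a,6,7,8,9,9a-octahydro-2-benzoxepine-4-carboxylate
Conditions: same flask as step 8 (Cu(OTf)2, (R,R)-Ph-box, TsCl 0.5 equiv, K2CO3, CH2Cl2, 0 °C); silica gel chromatography (more polar fraction)
Reagents that add atoms: none
Why: This is the slow-reacting partner of the kinetic resolution of step 8: the antipode that fits the chiral copper chelate poorly is not sulfonylated while the half equivalent of TsCl is consumed by the other, so it is left chemically unchanged and is separated from the much less polar tosylate 14 by chromatography, with no bond formed and no stereocentre touched.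

Step 10
Reactants: 14 primary tosylate tert-butyl ester
Product: 16 spiro-epoxide tert-butyl (5aR,6S,9R,9aR)-6-isopropyl-1-oxo-1,3,5a,6,7,8-hexahydro-9aH-spiro[2-benzoxepine-9,2′-oxirane]-4-carboxylate (oxirane oxygen equatorial on C9, oxirane CH2 axial)
Conditions: Cs2CO3, MeCN, 0 °C to rt
Reagents that add atoms: none
Why: Williamson-type 3-exo-tet closure of the tertiary alkoxide onto the neighbouring primary tosylate; the C9–O bond is not broken, so C9 keeps its configuration, and a carbonate base in an aprotic solvent should leave the lactone and the tert-butyl ester intact.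

Step 11
Reactants: 15 diol tert-butyl ester of the (5aS,6R,9S,9aS) antipode
Product: 17 diol acid (5aS,6R,9S,9aS)-9-hydroxy-9-(hydroxymethyl)-6-isopropyl-1-oxo-1,3,5a,6,7,8,9,9a-octahydro-2-benzoxepine-4-carboxylic acid
Conditions: CF3CO2H–CH2Cl2 (1:4), 0 °C to rt; evaporation from toluene, aq MeOH
Reagents that add atoms: none
Why: Acidolysis of a tert-butyl ester by alkyl–oxygen cleavage (loss of isobutene) should spare the lactone, the enoate and the diol at short reaction time, and the aqueous methanol treatment cleaves any trifluoroacetate formed at the primary hydroxyl; no stereocentre is involved.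

Step 12
Reactants: 16 spiro-epoxide tert-butyl ester; 17 diol acid
Product: 19 heterochiral dimer tert-butyl ester, via caesium carboxylate 18 (not isolated)
Conditions: Cs2CO3 (0.1 equiv), MeCN, 60 °C
Reagents that add atoms: none
Why: A small part of acid 17 is converted into its caesium carboxylate 18, which attacks the oxirane CH2 of 16 in an SN2 reaction from the side opposite to the ring oxygen; the C9 oxyanion set free is protonated at once by remaining 17, which regenerates carboxylate, so the base is needed only in a sub-stoichiometric amount and the medium never becomes more basic than a carboxylate. The closest known reaction type is the opening of terminal and 1,1-disubstituted epoxides at their CH2 group by carboxylic acids under carboxylate or onium-salt catalysis to give β-hydroxy esters. No ring is closed, only the three-membered oxirane is opened, and no new stereocentre arises: the C9–O bond of 16 is not broken, so C9 and the other seven stereocentres enter the dimer unchanged. The step needs regioselectivity for the CH2 carbon and chemoselectivity for the carboxylate over the two hydroxyls of 17; the first is secured by the fully substituted spiro carbon C9, which an SN2 nucleophile cannot reach, the second by the far greater nucleophilicity of the carboxylate in a buffered medium and by the tert-butyl ester that masks the only acid of 16 and so excludes oligomers. The same buffering protects the C9a–H next to the lactone carbonyl against elimination with opening of the oxirane, and the free diol against translactonisation. Because the partners are of opposite handedness, any mispaired minor antipode ends up in the homochiral diastereomer, which is removed by chromatography, so the dimer should be enantiomerically purer than either half.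

Step 13
Reactants: 19 heterochiral dimer tert-butyl ester
Product: 20 target (5aR,6S,9R,9aR)-9-hydroxy-9-({[(5aS,6R,9S,9aS)-9-hydroxy-9-(hydroxymethyl)-6-isopropyl-1-oxo-1,3,5a,6,7,8,9,9a-octahydro-2-benzoxepine-4-carbonyl]oxy}methyl)-6-isopropyl-1-oxo-1,3,5a,6,7,8,9,9a-octahydro-2-benzoxepine-4-carboxylic acid
Conditions: CF3CO2H–CH2Cl2 (1:4), 0 °C to rt; evaporation from toluene, aq MeOH, reversed-phase chromatography
Reagents that add atoms: none
Why: The same alkyl–oxygen acidolysis as in step 11, by then tested on the monomer; the inter-half ester is a primary alkyl ester that cannot ionise, so only the tert-butyl group should be lost and no stereocentre is affected.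

**Compound list**

1 | 4-isopropylcyclohexanone | CC(C)C1CCC(=O)CC1 | starting material
2 | (±)-cryptone, 4-isopropylcyclohex-2-en-1-one (racemic, R antipode drawn) | CC(C)[C@H]1CCC(=O)C=C1 | intermediate
3 | vinylmagnesium bromide | C=C[Mg]Br | starting material
4 | trimethyl{[(3R*,4R*)-3-ethenyl-4-isopropylcyclohex-1-en-1-yl]oxy}silane (racemic, trans) | CC(C)[C@H]1CCC(O[Si](C)(C)C)=C[C@@H]1C=C | intermediate
5 | lithium (3R*,4R*)-3-ethenyl-4-isopropylcyclohex-1-en-1-olate (racemic, not isolated) | CC(C)[C@H]1CCC([O-])=C[C@@H]1C=C.[Li+] | intermediate
6 | (3R*,4R*)-3-ethenyl-4-isopropylcyclohex-1-en-1-yl trifluoromethanesulfonate (racemic) | CC(C)[C@H]1CCC(OS(=O)(=O)C(F)(F)F)=C[C@@H]1C=C | intermediate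
7 | bis(pinacolatoboryl)methane | CC1(C)OB(CB2OC(C)(C)C(C)(C)O2)OC1(C)C | starting material
8 | 2-{[(3R*,4R*)-3-ethenyl-4-isopropylcyclohex-1-en-1-yl]methyl}-4,4,5,5-tetramethyl-1,3,2-dioxaborolane (racemic) | CC(C)[C@H]1CCC(CB2OC(C)(C)C(C)(C)O2)=C[C@@H]1C=C | intermediate
9 | tert-butyl 2-(bromomethyl)acrylate | C=C(CBr)C(=O)OC(C)(C)C | starting material
10 | potassium (1S*,2R*,3R*)-2-ethenyl-3-isopropyl-6-methylidenecyclohexane-1-carboxylate (racemic, not isolated) | CC(C)[C@H]1CCC(=C)[C@@H](C(=O)[O-])[C@@H]1C=C.[K+] | intermediate
11 | tert-butyl 2-({[(1S*,2R*,3R*)-2-ethenyl-3-isopropyl-6-methylidenecyclohexane-1-carbonyl]oxy}methyl)prop-2-enoate (racemic) | CC(C)[C@H]1CCC(=C)[C@@H](C(=O)OCC(=C)C(=O)OC(C)(C)C)[C@@H]1C=C | intermediate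
12 | tert-butyl (5aS*,6R*,9aS*)-6-isopropyl-9-methylidene-1-oxo-1,3,5a,6,7,8,9,9a-octahydro-2-benzoxepine-4-carboxylate (racemic) | CC(C)[C@H]1CCC(=C)[C@H]2C(=O)OCC(C(=O)OC(C)(C)C)=C[C@H]12 | intermediate
13 | tert-butyl (5aS*,6R*,9S*,9aS*)-9-hydroxy-9-(hydroxymethyl)-6-isopropyl-1-oxo-1,3,5a,6,7,8,9,9a-octahydro-2-benzoxepine-4-carboxylate (racemic) | CC(C)[C@H]1CC[C@@](O)(CO)[C@H]2C(=O)OCC(C(=O)OC(C)(C)C)=C[C@H]12 | intermediate
14 | tert-butyl (5aR,6S,9R,9aR)-9-hydroxy-6-isopropyl-9-{[(4-methylbenzenesulfonyl)oxy]methyl}-1-oxo-1,3,5a,6,7,8,9,9a-octahydro-2-benzoxepine-4-carboxylate | CC(C)[C@@H]1CC[C@](O)(COS(=O)(=O)c3ccc(C)cc3)[C@@H]2C(=O)OCC(C(=O)OC(C)(C)C)=C[C@@H]12 | intermediate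
15 | tert-butyl (5aS,6R,9S,9aS)-9-hydroxy-9-(hydroxymethyl)-6-isopropyl-1-oxo-1,3,5a,6,7,8,9,9a-octahydro-2-benzoxepine-4-carboxylate (single antipode) | CC(C)[C@H]1CC[C@@](O)(CO)[C@H]2C(=O)OCC(C(=O)OC(C)(C)C)=C[C@H]12 | intermediate
16 | tert-butyl (5aR,6S,9R,9aR)-6-isopropyl-1-oxo-1,3,5a,6,7,8-hexahydro-9aH-spiro[2-benzoxepine-9,2′-oxirane]-4-carboxylate | CC(C)[C@@H]1CC[C@]3(CO3)[C@@H]2C(=O)OCC(C(=O)OC(C)(C)C)=C[C@@H]12 | intermediate
17 | (5aS,6R,9S,9aS)-9-hydroxy-9-(hydroxymethyl)-6-isopropyl-1-oxo-1,3,5a,6,7,8,9,9a-octahydro-2-benzoxepine-4-carboxylic acid | CC(C)[C@H]1CC[C@@](O)(CO)[C@H]2C(=O)OCC(C(=O)O)=C[C@H]12 | intermediate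
18 | caesium (5aS,6R,9S,9aS)-9-hydroxy-9-(hydroxymethyl)-6-isopropyl-1-oxo-1,3,5a,6,7,8,9,9a-octahydro-2-benzoxepine-4-carboxylate (not isolated) | CC(C)[C@H]1CC[C@@](O)(CO)[C@H]2C(=O)OCC(C(=O)[O-])=C[C@H]12.[Cs+] | intermediate
19 | tert-butyl (5aR,6S,9R,9aR)-9-hydroxy-9-({[(5aS,6R,9S,9aS)-9-hydroxy-9-(hydroxymethyl)-6-isopropyl-1-oxo-1,3,5a,6,7,8,9,9a-octahydro-2-benzoxepine-4-carbonyl]oxy}methyl)-6-isopropyl-1-oxo-1,3,5a,6,7,8,9,9a-octahydro-2-benzoxepine-4-carboxylate | CC(C)[C@H]1CC[C@@](O)(CO)[C@H]2C(=O)OCC(C(=O)OC[C@@]3(O)CC[C@@H](C(C)C)[C@@H]4C=C(C(=O)OC(C)(C)C)COC(=O)[C@H]43)=C[C@H]12 | intermediate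
20 | CNP0340505.1, the free acid of 19 | CC(C)[C@H]1CC[C@@](O)(CO)[C@H]2C(=O)OCC(C(=O)OC[C@@]3(O)CC[C@@H](C(C)C)[C@@H]4C=C(C(=O)O)COC(=O)[C@H]43)=C[C@H]12 | target

**Count**

Total step count: 13 (steps 8 and 9 are the two outcomes of one flask operation, so 12 operations).
Longest linear sequence: 11 steps (steps 1 to 7, then 8, 10, 12 and 13; the branch through steps 9 and 11 is equally long).

**Steps most likely to fail**

1. Step 8 (new method; the recovery in step 9 depends on it). The chiral copper complex may discriminate the antipodes poorly, because the stereocentres that distinguish them sit on the ring beside the chelated diol. Tosylate and recovered diol would then both be of low enantiomeric purity. The neopentyl-type primary hydroxyl may also sulfonylate slowly. The fallback sets out from racemic diol 13 and returns at 14 and 15. Racemic 13 is resolved by preparative chromatography on a chiral stationary phase (immobilised amylose tris(3,5-dimethylphenylcarbamate), supercritical CO2–MeOH). This gives 15 directly, together with its antipode, the (5aR,6S,9R,9aR)-diol tert-butyl ester F1. F1 is then sulfonylated at the primary hydroxyl only (TsCl, Et3N, catalytic Bu2SnO, CH2Cl2, rt) to give 14.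

2. Step 5. CO2 may be captured at the exocyclic terminus of the allylcopper or with a low facial preference, the allylboronate may be protodeboronated by tert-butoxide, or the exocyclic alkene may migrate into conjugation during the one-pot alkylation. The fallback sets out from allylboronate 8 and returns at triene diester 11. Thermal allylboration of formaldehyde (paraformaldehyde, toluene, 80 °C) runs through a closed six-membered transition state and therefore always bonds the γ ring carbon. The face anti to the vinyl group is again the open one, and the product is homoallylic alcohol F2. Jones oxidation (CrO3, H2SO4, acetone, 0 °C; hexavalent chromium) gives β,γ-unsaturated acid F3 under acidic conditions that should not move the alkene. F3 is O-alkylated with bromide 9 (KHCO3, DMF, rt) to give 11.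

3. Step 12. SN2 attack at the axial oxirane CH2 must pass over the ring face that carries the syn-axial hydrogens and may be slow. Deprotonation at C9a with β-elimination of the oxirane, or translactonisation of the free diol, could then overtake the union. The fallback makes the inter-half ester from the acyl side instead. It sets out from diol acid 17 and from racemic diol 13, and returns at target 20. The antipodal diol tert-butyl ester F1 is taken from 13 by the chromatographic resolution described under the first fallback. Acid 17 is protected as spiro-acetonide acid F4 (2-methoxypropene, catalytic pyridinium p-toluenesulfonate, CH2Cl2; aqueous work-up frees the carboxyl). Carbodiimide esterification of F4 with the primary hydroxyl of F1 (EDC·HCl, DMAP, CH2Cl2; the tertiary hydroxyl does not acylate) gives the acetonide-protected dimer tert-butyl ester F5. Aqueous CF3CO2H in CH2Cl2 removes the acetonide and the tert-butyl ester together and gives 20.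

**Further compounds**

F1 | step 8 | tert-butyl (5aR,6S,9R,9aR)-9-hydroxy-9-(hydroxymethyl)-6-isopropyl-1-oxo-1,3,5a,6,7,8,9,9a-octahydro-2-benzoxepine-4-carboxylate (antipode of 15) | CC(C)[C@@H]1CC[C@](O)(CO)[C@@H]2C(=O)OCC(C(=O)OC(C)(C)C)=C[C@@H]12
F2 | step 5 | [(1S*,2R*,3R*)-2-ethenyl-3-isopropyl-6-methylidenecyclohexyl]methanol (racemic) | CC(C)[C@H]1CCC(=C)[C@@H](CO)[C@@H]1C=C
F3 | step 5 | (1S*,2R*,3R*)-2-ethenyl-3-isopropyl-6-methylidenecyclohexane-1-carboxylic acid (racemic) | CC(C)[C@H]1CCC(=C)[C@@H](C(=O)O)[C@@H]1C=C
F4 | step 12 | acetonide of 17 (2,2-dimethyl-1,3-dioxolane spiro-fused at C9 through the C9 oxygen and the CH2–O, free C4 carboxylic acid) | CC(C)[C@H]1CC[C@@](OC3(C)C)(CO3)[C@H]2C(=O)OCC(C(=O)O)=C[C@H]12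
F5 | step 12 | acetonide of 19 (diol of the (5aS,6R,9S,9aS) half as 2,2-dimethyl-1,3-dioxolane, tert-butyl ester on the other half) | CC(C)[C@H]1CC[C@@](OC5(C)C)(CO5)[C@H]2C(=O)OCC(C(=O)OC[C@@]3(O)CC[C@@H](C(C)C)[C@@H]4C=C(C(=O)OC(C)(C)C)COC(=O)[C@H]43)=C[C@H]12
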